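## Structural features

The target is a briarane. A cyclohexane (ring A: C1, C14, C13, C12, C11, C10) is trans-fused through C1 and C10 to a ten-membered carbocycle (ring B: C1 to C10). Ring B carries a γ-lactone across C7 and C8 (O7–C19(=O)–C17–C8).

There are twelve stereocentres in two unbroken rows. Ring A holds the quaternary C1, the all-cis 12,13,14-triol as three different esters, the spiro-epoxide carbon C11 (its oxygen on the face of the three ester oxygens and of C2), and C10. The row continues through C9, the tertiary carbinol C8, C7 and the chloride carbon C6, with C17 on the lactone and C2 next to C1.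

The fragile groups are:
- the 1,1-disubstituted oxirane (acid);
- the secondary allylic chloride beside the C5=C16 methylene (ionisation, SN2′, reducing metals);
- the β-hydroxy γ-lactone with an epimerisable C17 (base, dehydration);
- five esters of three kinds on partly cis-vicinal oxygens (acyl migration).

The real difficulty is twofold. A ten-membered ring must be closed between the quaternary C1 and the fully substituted C8. The C6–C9 row must be set on an open chain without a rigid template.

The key step exploits that C9–C8–C7–C6–C5–C4 is a six-carbon chain with oxygen on C9, C8, C7 and (before the chloride) C6. C8 and C7 have the configurations of C2 and C3 of D-mannitol, and C6 that of C4 after one inversion. The lactone then lacks only the C8–C17 bond, which a carbenoid tethered to O7 can make by insertion into the C8–H bond with retention.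

## Logic of the disconnections

**47 ⇒ 44.** The acyl–oxygen bonds at O9, O12 and O13 and the two C–O bonds of the oxirane are cut first (47 → 46 → 45 → 44), because the epoxide and the mixed ester pattern are the most sensitive features. This leaves 44, with a free cis-12,13-diol and a free C9 hydroxyl. The forward steps must acylate O13 before O12, epoxidise C11=C20 on the face of O12 in the presence of C5=C16, and acetylate two secondary hydroxyls beside the tertiary O8–H.

**44 ⇒ 42.** The C6–Cl bond is cut next (44 → 43 → 42). The allylic chloride becomes the allylic alcohol of opposite configuration, which is the configuration the chain inherits from 1. No halide then has to pass the chromium, zinc and fluoride steps. The demand is an SN2 displacement with inversion at a secondary allylic ring carbon without allylic transposition.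

**42 ⇒ 40.** Both exocyclic C=C bonds (C5=C16 and C11=C20) are cut together (42 → 41 → 40), giving a diketone. C16 and C20 then come from one reagent in one operation. The forward step must transfer methylene without enolisation, since both ketones have α-stereocentres and β-oxygen leaving groups.

**40 ⇒ 36.** The C5 carbonyl is taken back to an allylic alcohol and C3–C4 to an E-alkene (40 → 39 → 38 → 37 → 36). With C3=C4 in place, O5–H is the only allylic hydroxyl, so C5 can be told from C6 without two kinds of protecting group. The forward steps need an allylic oxidation beside a free C6 hydroxyl and a saturation of the enone alkene that spares the allylic C2 ester.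

**36 ⇒ 34.** Ring B is opened at C2–C3 (36 → 35 → 34) to an aldehyde and an alkenyl iodide. This ring bond joins a carbonyl carbon to an sp2 carbon that is cheap to make on the chain. The gain is an open-chain seco compound. The closure must form a ten-membered ring at a neopentyl aldehyde, leave the C11 ketone alone, and set C2.

**34 ⇒ 29 + 16.** The C9–C10 bond is cut (34 → 33 → 32 → 29 + 16) as an aldol addition. This is the most convergent cut: ring A and the lactone-bearing chain become separate fragments of similar size. The forward step needs an enolate formed toward C10 only, attack on the face of C15, and a syn relationship between C10 and C9.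

**16 ⇒ 8.** Fragment 16 goes back through 15, 14, 13, 12, 11, 10 and 9 to 8. Only C3=C4 (an olefination) is a skeletal bond; the rest are changes of oxidation level and protection. The demand is that the two dioxolanes of 8 open one after the other.

**8 ⇒ 7.** The C8–C17 bond is cut and the lactone ring is opened. This removes the quaternary stereocentre and returns to an acyclic hexitol ester. The forward step must insert at C8–H, not at C6–H, with retention.

**7 ⇒ 1, 3, 4.** The diazo group goes back to a sulfonylhydrazone (7 → 6), the ester bond is cut to 2 and 5, and 2 and 5 go back to 1 and to 3 and 4. The demand is one acylation per hydroxyl of the C2-symmetric diol 1.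

**29 ⇒ 17 + 18.** The C11 carbonyl goes back to the C10=C11 alkene (29 → 28 → 26 → 25 → 24). The alkene goes back to a bromide and then to an oxygen bridge between C11 and C14 (24 → 23 → 22). The bridge hides the 1,4-cis relationship and allows all-cis oxygenation from the convex face (22 → 21 → 20). Finally C1–C14 and C10–C11 are cut in a cycloaddition (20 → 19 → 17 + 18). The demands are enantiofacial control in the cycloaddition and opening of the bridge at C11, not at C14.

## Other disconnections considered

**Alternative 1:** ring B is cut at C6–C7 as the last ring bond. In the forward step CrCl2 (divalent chromium) turns an allylic bromide at C16 into a γ-chloroallyl chromium species. This adds through C6 to a C7 aldehyde and gives the chlorohydrin A1 with the C5=C16 methylene in place.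
- *In its favour:* the chloride, the C7 carbinol and the exocyclic alkene arise in one step. The anti relationship of chlorine and oxygen expected from a chair transition state is the one in the target. No substitution at a ring carbon is needed. On the C6 problem this is better than the chosen plan.
- *Against it here:* C8 and C17 must be set earlier on an acyclic precursor without help from the chiral pool. The C7 aldehyde sits on the fully substituted C8, so addition is hindered and its facial control is uncertain. All ring A esters and the oxirane are already present in A1 and so meet Lewis-acidic trivalent chromium.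
- *Comparison:* structurally both plans end ring B construction with a chromium-mediated closure. Mechanistically the two closures are equally well founded. In step count the alternative saves the two C6 steps and the C5 methylenation but spends steps on C8 and C17. The chosen plan is stronger where the alternative is weakest (C8, C7) and weaker at C6.

**Alternative 2:** ring A is cut at C1–C14 and C10–C11. The forward step is an endo Diels–Alder reaction of an E-enal (C2, C1, C10, with C9 already attached) with a 1,4-diacetoxy diene. It gives A2 with C1, C10, C11 and C14 set.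
- *In its favour:* four ring A stereocentres, including the quaternary C1, form in one concerted step. The C9–C10 bond exists from the start, so the intermolecular aldol between two hindered partners is avoided. On this point, and on the length of the ring A synthesis (one step against nine), it is better.
- *Against it here:* a β-substituted α-methyl enal is a slow dienophile toward a moderately electron-rich diene. Facial control rests on one dioxolane stereocentre. C12=C13 must then be dihydroxylated on the face of both acetoxy groups, against the steric bias. C8 starts as a dioxolane CH2 and must be built into the tertiary carbinol with C7 and C17, which costs two C–C bonds and two stereocentres.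
- *Comparison:* the chosen plan takes C8 and C7 from the hexitol and makes C17 in one insertion. It gets the all-cis oxygens from the exo face of an oxygen-bridged alkene. It is therefore shorter on the lactone side and longer on ring A. For the C1/C10 relationship the concerted cycloaddition is the more predictable mechanism.

**Alternative 3:** the C1–C10 bond is cut across a fourteen-membered epoxy macrocycle. In the forward step Cp2TiCl (trivalent titanium) opens the C1–C14 epoxide to the tertiary C1 radical. The radical attacks C10 of the E-C10=C11 alkene across the ring. The sequence ends as the C11=C20 methylene and a C14 hydroxyl, giving A3.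
- *In its favour:* it follows the likely biogenesis. Rings A and B, C1, C10, C14 and the C11=C20 handle all come in one step. The C14 hydroxyl arrives free and distinct from O12 and O13. In step economy of core formation and in differentiation of O14 it is better than the chosen plan.
- *Against it here:* the macrocyclic precursor must already hold the lactone, the C5 ketone, the C6 silyl ether and three esters, and needs its own macrocyclisation. The facial course depends on the conformation of a flexible ring. The C11 radical (or its titanium adduct) lies next to the C12 acetate, so loss of acetate competes with the wanted β-hydride loss toward C20.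
- *Comparison:* A3 still has the C5 ketone and the C6 oxygen of inverted configuration, so the late C5 and C6 steps are the same as in the chosen plan (equal). The chosen plan is longer, but each stereocentre is tied to a named control element.

Key step: step 5

Assumption: in step 14 the antipode of the oxazaborolidine catalyst is chosen so that the cycloadduct has the absolute configuration drawn for 19.

Assumption: 8 may form as a mixture at C17; step 6 is taken to converge it to the epimer drawn.

Remark: the configurations of 7 and 8 were checked atom by atom against 47. C8, C7 and C17 of 8 match the target and C6 has the opposite sense, as a later inversion requires. No structure needed correction. The precursor keeps its benzoate and both acetonides. The weak point, two acetonides that look alike, is met by the key step itself (the C8/C9 dioxolane becomes 4,4-disubstituted) and by removing the benzoate before the first hydrolysis.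

Step 1
Reactants: 1 1,2:5,6-di-O-isopropylidene-D-mannitol
Product: 2 3-O-benzoyl-1,2:5,6-di-O-isopropylidene-D-mannitol (the same compound as the 4-O-benzoate; the free hydroxyl is the future O7)
Conditions: BzCl (1.05 equiv), Me2SnCl2 (cat.), K2CO3, THF, rt
Reagents that add atoms: benzoyl chloride, O=C(Cl)c1ccccc1
Why: Tin-catalysed monoacylation of a 1,2-diol: the cyclic stannylene activates one oxygen and the first benzoate deactivates its neighbour, so the dibenzoate is held back; the two hydroxyls of 1 are related by the C2 axis, so only one monobenzoate exists.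

Step 2
Reactants: 3 pyruvic acid; 4 p-toluenesulfonohydrazide
Product: 5 2-(p-tolylsulfonylhydrazono)propanoic acid
Conditions: aq. HCl (1 M), 60 °C then 0 °C
Reagents that add atoms: none
Why: Condensation of a ketone with a sulfonylhydrazide (hydrazone formation); the acid crystallises from the aqueous medium.

Step 3
Reactants: 2 3-O-benzoyl-1,2:5,6-di-O-isopropylidene-D-mannitol; 5 2-(p-tolylsulfonylhydrazono)propanoic acid
Product: 6 4-O-benzoyl-1,2:5,6-di-O-isopropylidene-3-O-[2-(p-tolylsulfonylhydrazono)propanoyl]-D-mannitol
Conditions: DCC, DMAP (cat.), CH2Cl2, 0 °C to rt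
Reagents that add atoms: none
Why: Carbodiimide (Steglich) esterification of the remaining secondary hydroxyl; no stereocentre is touched and the acetonides and the benzoate are inert.

Step 4
Reactants: 6 4-O-benzoyl-1,2:5,6-di-O-isopropylidene-3-O-[2-(p-tolylsulfonylhydrazono)propanoyl]-D-mannitol
Product: 7 4-O-benzoyl-3-O-(2-diazopropanoyl)-1,2:5,6-di-O-isopropylidene-D-mannitol
Conditions: DBU, CH2Cl2, 0 °C to rt
Reagents that add atoms: none
Why: Bamford–Stevens-type elimination: DBU removes the sulfonylhydrazone N–H proton and p-toluenesulfinate leaves, giving the α-diazo ester; no strong base is needed, so the benzoate does not migrate.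

Step 5
Reactants: 7 4-O-benzoyl-3-O-(2-diazopropanoyl)-1,2:5,6-di-O-isopropylidene-D-mannitol
Product: 8 spiro γ-lactone (C19 carbonyl on O7, C17 bonded to C8, C8 spiro to the C8/C9 acetonide, C18 methyl cis to O8, C6 benzoate, C4/C5 acetonide)
Conditions: Rh2(O2CCPh3)4 (1 mol%), CH2Cl2, −78 °C to rt, slow addition of 7
Reagents that add atoms: none
Why: The dirhodium carboxylate takes up the diazo carbon C17, N2 leaves, and the electrophilic carbenoid inserts into the C8–H bond through a three-centre transition state in which the C–C and C–H bonds form as the metal departs. The closest known reaction type is the dirhodium tetracarboxylate-catalysed intramolecular C–H insertion of α-diazo esters into ether C–H bonds that gives γ-lactones. The lactone closes in the 1,5 mode (five-membered ring), which is favoured over the 1,6 insertions at C9 and C5. C8 becomes the fully substituted carbinol carbon with retention, so it keeps the configuration of C2 of D-mannitol, and C7 is untouched. C17 is set by the orientation of the methyl group in the transition state (expected away from the dioxolane ring) and, being epimerisable, converges in step 6. The step needs insertion at C8–H and not at C6–H: C8–H is a dioxolane C–H activated by oxygen, and C6–H is deactivated by the benzoate. It must also outrun the 1,2-hydride shift to the acrylate and attack on the dioxolane oxygen, for which the bulky triphenylacetate ligands, low temperature and slow addition are chosen. As a further gain the C8/C9 dioxolane becomes 4,4-disubstituted and so differs from the C4/C5 one.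

Step 6
Reactants: 8 spiro γ-lactone with C6 benzoate
Product: 9 C6 alcohol of the spiro lactone (both acetonides kept)
Conditions: K2CO3 (0.2 equiv), MeOH, 0 °C; pH 7 work-up
Reagents that add atoms: none
Why: Carbonate-catalysed transesterification removes the benzoate as methyl benzoate; the γ-lactone, if opened, closes again (5-exo) on neutral work-up, and C17 equilibrates through the lactone enolate to the needed epimer, with the methyl group cis to the C7 side chain and trans to C9.

Step 7
Reactants: 9 C6 alcohol of the spiro lactone
Product: 10 C4,C5,C6-triol (C8/C9 spiro acetonide kept)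
Conditions: AcOH/H2O (3:2), rt
Reagents that add atoms: none
Why: Acid-catalysed acetal hydrolysis: the 4-monosubstituted dioxolane next to the free C6 hydroxyl opens faster than the 4,4-disubstituted spiro dioxolane, which is slowed by gem-disubstitution and by the electron-withdrawing lactone.

Step 8
Reactants: 10 C4,C5,C6-triol
Product: 11 C4,C5,C6-tris(triethylsilyl) ether
Conditions: Et3SiOTf, 2,6-lutidine, CH2Cl2, −78 °C
Reagents that add atoms: triethylsilyl triflate, CC[Si](CC)(CC)OS(=O)(=O)C(F)(F)F
Why: Silyl triflate silylation of one primary and two secondary hydroxyls; the hindered base keeps the acetonide and the lactone intact.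

Step 9
Reactants: 11 C4,C5,C6-tris(triethylsilyl) ether
Product: 12 C4 aldehyde (O5 and O6 as triethylsilyl ethers)
Conditions: (COCl)2, DMSO, CH2Cl2, −78 to −35 °C; Et3N
Reagents that add atoms: none
Why: Swern oxidation applied directly to a primary triethylsilyl ether: the chlorosulfonium salt cleaves and oxidises the primary Si–O bond while secondary silyl ethers persist; epimerisation at C5 in the α-silyloxy aldehyde is harmless because C5 ends as an sp2 carbon.

Step 10
Reactants: 12 C4 aldehyde
Product: 13 (E)-alkenyl iodide (C3=C4, iodine on C3)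
Conditions: CrCl2, CHI3, THF, 0 °C to rt
Reagents that add atoms: iodoform, IC(I)I
Why: Takai olefination: the gem-dichromium species from CHI3 adds to the aldehyde and eliminates to the E-alkenyl iodide; the reagent is not basic, so the lactone and C6 are safe; C3 enters here.

Step 11
Reactants: 13 (E)-alkenyl iodide
Product: 14 tetraol (hydroxyls on C5, C6, C8 and C9; lactone and alkenyl iodide kept)
Conditions: aq. HCl (1 M), THF, rt, short reaction time
Reagents that add atoms: none
Why: Aqueous acid hydrolyses the remaining dioxolane and, unavoidably, the two secondary silyl ethers; the short reaction time limits acyl transfer of the lactone from O7 to the freed O9.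

Step 12
Reactants: 14 tetraol
Product: 15 tetrakis(triethylsilyl) ether (O5, O6, O8, O9)
Conditions: Et3SiOTf (excess), 2,6-lutidine, CH2Cl2, −78 to 0 °C
Reagents that add atoms: triethylsilyl triflate, CC[Si](CC)(CC)OS(=O)(=O)C(F)(F)F
Why: Exhaustive silylation; the triflate is needed for the tertiary C8 hydroxyl.

Step 13
Reactants: 15 tetrakis(triethylsilyl) ether
Product: 16 C9 aldehyde (chain fragment: lactone, O5, O6 and O8 triethylsilyl ethers, E-alkenyl iodide)
Conditions: (COCl)2, DMSO, CH2Cl2, −78 to −30 °C; Et3N
Reagents that add atoms: none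
Why: The same direct Swern oxidation as in step 9: the only primary silyl ether (O9) is oxidised and the tertiary and secondary ones stay; the aldehyde has no α-hydrogen and can neither epimerise nor self-condense.

Step 14
Reactants: 17 furan; 18 methacrolein
Product: 20 exo-2-(hydroxymethyl)-endo-2-methyl-7-oxabicyclo[2.2.1]hept-5-ene, via exo-aldehyde 19 (not isolated)
Conditions: 2-butyl-4-(1H-indol-3-ylmethyl)-3-(p-tolylsulfonyl)-1,3,2-oxazaborolidin-5-one (10 mol%, single enantiomer), CH2Cl2, −78 °C; then NaBH4, MeOH, −78 to 0 °C
Reagents that add atoms: none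
Why: Chiral Lewis acid-catalysed Diels–Alder reaction of furan with a 2-substituted acrolein: the catalyst shields one face of the enal and the formyl group ends exo (methyl endo), which sets C1 of the target and puts C2 on the side of the oxygen bridge; reduction in the same flask stops the retro-reaction.

Step 15
Reactants: 20 exo-2-(hydroxymethyl)-endo-2-methyl-7-oxabicyclo[2.2.1]hept-5-ene
Product: 21 exo,exo-5,6-diol of 20 (triol)
Conditions: OsO4 (cat.), N-methylmorpholine N-oxide, acetone/H2O, rt
Reagents that add atoms: N-methylmorpholine N-oxide, C[N+]1([O-])CCOCC1; water, O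
Why: Catalytic dihydroxylation (Upjohn conditions): OsO4 adds to the exo face of the bicyclic alkene, syn to the oxygen bridge, so O12, O13 and the bridge oxygen (later O14) are all cis to each other and to C2.

Step 16
Reactants: 21 triol
Product: 22 tris(tert-butyldimethylsilyl) ether of 21
Conditions: tBuMe2SiOTf, 2,6-lutidine, CH2Cl2, 0 °C
Reagents that add atoms: tert-butyldimethylsilyl triflate, CC(C)(C)[Si](C)(C)OS(=O)(=O)C(F)(F)F
Why: Silylation of the primary and the two exo secondary hydroxyls; silyl ethers tolerate the Lewis acid of step 17 and are not enolate-sensitive later.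

Step 17
Reactants: 22 tris(tert-butyldimethylsilyl) ether
Product: 23 bromo acetate (cyclohexane: C14 acetate, C11 bromide trans to it, C12 and C13 silyl ethers cis to the acetate, C1 with methyl and CH2OSi)
Conditions: MgBr2·OEt2, Ac2O, MeCN, rt
Reagents that add atoms: acetic anhydride, CC(=O)OC(C)=O; magnesium bromide, [Mg+2].[Br-].[Br-]
Why: Acylative cleavage of the strained bridging ether: the oxygen is acetylated and bromide opens the oxonium ion by SN2 at C11, the bridgehead that is not neopentyl, with inversion; O14 keeps its configuration and leaves the step as the acetate that the target needs.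

Step 18
Reactants: 23 bromo acetate
Product: 24 cyclohexene (C10=C11)
Conditions: DBU, toluene, 80 °C
Reagents that add atoms: none
Why: E2 elimination: the only hydrogen anti-periplanar to the axial C11–Br bond is on C10 (H12 is cis to bromine), so the alkene forms at C10=C11.

Step 19
Reactants: 24 cyclohexene
Product: 25 primary alcohol (C2–OH)
Conditions: HF·pyridine, pyridine, THF, 0 °C
Reagents that add atoms: none
Why: Fluoride cleaves the primary silyl ether much faster than the two secondary ones; the buffered medium leaves the acetate in place.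

Step 20
Reactants: 25 primary alcohol
Product: 26 C2 triethylsilyl ether
Conditions: Et3SiCl, imidazole, CH2Cl2, 0 °C
Reagents that add atoms: chlorotriethylsilane, CC[Si](Cl)(CC)CC
Why: Silylation; the primary triethylsilyl ether is the group that step 25 oxidises directly.

Step 21
Reactants: 26 C2 triethylsilyl ether
Product: 28 C11 alcohol, via alkylborane 27 (not isolated)
Conditions: 9-BBN, THF, 60 °C; then NaBO3·4H2O, THF/H2O, rt
Reagents that add atoms: sodium perborate, B1(OO1)[O-].[Na+]
Why: Hydroboration–oxidation: boron goes to C11, away from the neopentyl C10 and next to the allylic silyloxy carbon, anti to O12; the C11 configuration is lost in step 22, and perborate oxidises the borane without cleaving the acetate.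

Step 22
Reactants: 28 C11 alcohol
Product: 29 ring A ketone (C11 carbonyl, C10 methylene, C12 and C13 tert-butyldimethylsilyl ethers, C14 acetate, C2 triethylsilyl ether)
Conditions: Dess–Martin periodinane, NaHCO3, CH2Cl2, rt
Reagents that add atoms: none
Why: Dess–Martin oxidation of a secondary alcohol under buffered, non-basic conditions, so the β-silyloxy ketone does not eliminate.

Step 23
Reactants: 29 ring A ketone; 16 C9 aldehyde
Product: 32 aldol adduct (C9–C10 bond, free C9 hydroxyl), via lithium enolate 30 (not isolated), via titanium enolate 31 (not isolated)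
Conditions: LiN(SiMe3)2, THF, −78 °C; ClTi(OiPr)3, −78 to −40 °C; then 16, −78 °C
Reagents that add atoms: none
Why: Directed aldol addition: the amide base removes a C10 proton (the methylene, not the silyloxy methine C12 and not the acetate), and the triisopropoxytitanium enolate of a cyclic ketone adds to aldehydes with syn selectivity. The aldehyde should approach C10 on the face of the C15 methyl group, anti to the CH2OSiEt3 branch, which sets C10. The syn relationship then sets C9, since the aldehyde has little facial bias of its own (both ring carbons flanking C8 turn a hydrogen toward C9).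

Step 24
Reactants: 32 aldol adduct
Product: 33 C9 triethylsilyl ether
Conditions: Et3SiOTf, 2,6-lutidine, CH2Cl2, −78 °C
Reagents that add atoms: triethylsilyl triflate, CC[Si](CC)(CC)OS(=O)(=O)C(F)(F)F
Why: Silylation of the hindered β-hydroxy ketone blocks retro-aldol cleavage and lactol formation with the later C2 aldehyde.

Step 25
Reactants: 33 C9 triethylsilyl ether
Product: 34 C2 aldehyde (seco compound with alkenyl iodide)
Conditions: (COCl)2, DMSO, CH2Cl2, −78 to −35 °C; Et3N
Reagents that add atoms: none
Why: Direct Swern oxidation of the single primary triethylsilyl ether (O2); the secondary and tertiary silyl ethers, the ketone, the lactone and the alkenyl iodide are inert.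

Step 26
Reactants: 34 C2 aldehyde
Product: 35 ring B allylic alcohol (C2–OH, E-C3=C4, ten-membered ring closed)
Conditions: CrCl2 (excess), NiCl2 (1 mol%), DMSO, rt, high dilution
Reagents that add atoms: none
Why: Nozaki–Hiyama–Kishi reaction: zerovalent nickel inserts into the C–I bond, the alkenyl group passes to trivalent chromium and adds to the aldehyde only (not to the C11 ketone or the esters), closing the ten-membered ring with retention of the E geometry. C2 should form with the chromium-bound oxygen turned to the outside of the ring, as in the target.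

Step 27
Reactants: 35 ring B allylic alcohol
Product: 36 C2 isobutyrate
Conditions: isobutyryl chloride, pyridine, DMAP (cat.), CH2Cl2, 0 °C to rt
Reagents that add atoms: isobutyryl chloride, CC(C)C(Cl)=O
Why: Acylation of the secondary alcohol with the acid chloride and DMAP installs the final C2 ester, which is hindered enough to survive all later steps.

Step 28
Reactants: 36 C2 isobutyrate
Product: 37 C5,C6-diol (O8 and O9 triethylsilyl ethers kept)
Conditions: PPTS, MeOH/CH2Cl2, 0 °C
Reagents that add atoms: none
Why: Mild acid methanolysis removes the two unhindered secondary triethylsilyl ethers; the tertiary O8 and crowded O9 triethylsilyl ethers and the tert-butyldimethylsilyl ethers react much more slowly.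

Step 29
Reactants: 37 C5,C6-diol
Product: 38 C5 enone (C5=O conjugated to C3=C4, free C6 hydroxyl)
Conditions: MnO2 (activated, excess), CH2Cl2, rt
Reagents that add atoms: none
Why: MnO2 oxidises only allylic alcohols, so the C5 hydroxyl (next to C3=C4) is oxidised and the C6 hydroxyl is not, which tells C5 from C6; the other allylic oxygen, O2, is already an ester.

Step 30
Reactants: 38 C5 enone
Product: 39 C6 triethylsilyl ether of the enone
Conditions: Et3SiCl, imidazole, DMAP (cat.), DMF, 0 °C
Reagents that add atoms: chlorotriethylsilane, CC[Si](Cl)(CC)CC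
Why: Silylation with the chloride and imidazole protects the α′-hydroxy enone against ketol isomerisation without forming a silyl enol ether.

Step 31
Reactants: 39 C6 triethylsilyl ether of the enone
Product: 40 diketone (C5 and C11 carbonyls, C3–C4 saturated)
Conditions: 2-nitrobenzenesulfonylhydrazide, Et3N, CH2Cl2, rt
Reagents that add atoms: none
Why: Diimide, made in the flask from the sulfonylhydrazide, transfers H2 to the strained, electron-poor E-alkene; unlike palladium-catalysed hydrogenation it cannot cleave the allylic C2 ester or reduce the ketones.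

Step 32
Reactants: 40 diketone
Product: 41 bis(methylene) compound (C5=C16 and C11=C20)
Conditions: Zn, CH2Br2, TiCl4, THF/CH2Cl2, 0 °C to rt
Reagents that add atoms: dibromomethane, BrCBr
Why: Takai–Lombardo methylenation: the gem-dimetallic methylene reagent is not basic, so neither ketone is enolised (no β-elimination of O7, O9 or O13, no epimerisation at C6, C10 or C12), and esters and the lactone do not react; C16 and C20 enter together.

Step 33
Reactants: 41 bis(methylene) compound
Product: 42 triol (free hydroxyls on C6, C8 and C9; O12 and O13 silyl ethers kept)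
Conditions: HF·pyridine, pyridine, THF, 0 °C to rt
Reagents that add atoms: none
Why: Buffered fluoride removes the triethylsilyl ethers and leaves the tert-butyldimethylsilyl ethers on O12 and O13, so the C6 hydroxyl is the only unhindered secondary hydroxyl; a triethylsilyl group left on O9 would fall in step 35.

Step 34
Reactants: 42 triol
Product: 43 C6 chloride (configuration inverted)
Conditions: PPh3, hexachloroacetone, CH2Cl2, 0 °C
Reagents that add atoms: hexachloroacetone, ClC(Cl)(Cl)C(=O)C(Cl)(Cl)Cl
Why: Chlorination through the alkoxyphosphonium salt: chloride displaces the activated oxygen by SN2 with inversion, giving the C6 configuration of the target. PPh3 with hexachloroacetone is the variant known to convert secondary allylic alcohols without allylic transposition; the C7 acyloxy group disfavours ionisation, and the tertiary O8 and crowded O9 hydroxyls are too hindered to react.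

Step 35
Reactants: 43 C6 chloride
Product: 44 tetraol (free hydroxyls on C8, C9, C12 and C13)
Conditions: HF·pyridine, THF, rt
Reagents that add atoms: none
Why: Unbuffered HF·pyridine cleaves the two secondary tert-butyldimethylsilyl ethers; the allylic chloride, the alkenes and the esters tolerate it.

Step 36
Reactants: 44 tetraol
Product: 45 C13 isovalerate
Conditions: isovaleryl chloride (1.1 equiv), Me2SnCl2 (5 mol%), iPr2NEt, THF, 0 °C
Reagents that add atoms: isovaleryl chloride, CC(C)CC(Cl)=O
Why: Tin-catalysed regioselective acylation of a cis-1,2-diol: the stannylene of the 12,13-diol is acylated at the equatorial O13 (O12 is axial and allylic); the C8 and C9 hydroxyls are too hindered.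

Step 37
Reactants: 45 C13 isovalerate
Product: 46 spiro-epoxide (C11–C20 oxirane, oxygen cis to O12)
Conditions: VO(acac)2 (cat.), tBuOOH, CH2Cl2, 0 °C
Reagents that add atoms: tert-butyl hydroperoxide, CC(C)(C)OO
Why: Vanadium-catalysed hydroxyl-directed epoxidation: the vanadate ester of the allylic C12 hydroxyl delivers oxygen to the same face of C11=C20, giving the epoxide oxygen cis to O12 as in the target; C5=C16 has no directing hydroxyl and is deactivated by the allylic chloride.

Step 38
Reactants: 46 spiro-epoxide
Product: 47 CNP0231073.1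
Conditions: Ac2O, pyridine, DMAP (cat.), CH2Cl2, 0 °C to rt
Reagents that add atoms: acetic anhydride, CC(=O)OC(C)=O
Why: Acetylation of the secondary hydroxyls at C9 and C12 with DMAP catalysis; the tertiary C8 hydroxyl is left, and the conditions are too mild to open the epoxide or to move the other esters.

## Compound list

1 | 1,2:5,6-di-O-isopropylidene-D-mannitol | C1OC(C)(C)O[C@H]1[C@@H](O)[C@H](O)[C@H]2COC(C)(C)O2 | starting material
2 | 3-O-benzoyl-1,2:5,6-di-O-isopropylidene-D-mannitol | C1OC(C)(C)O[C@H]1[C@@H](O)[C@H](OC(=O)c2ccccc2)[C@H]3COC(C)(C)O3 | intermediate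
3 | pyruvic acid | CC(=O)C(O)=O | starting material
4 | p-toluenesulfonohydrazide | Cc1ccc(cc1)S(=O)(=O)NN | starting material
5 | 2-(p-tolylsulfonylhydrazono)propanoic acid | CC(=NNS(=O)(=O)c1ccc(C)cc1)C(O)=O | intermediate
6 | 4-O-benzoyl-1,2:5,6-di-O-isopropylidene-3-O-[2-(p-tolylsulfonylhydrazono)propanoyl]-D-mannitol | C1OC(C)(C)O[C@H]1[C@@H](OC(=O)C(C)=NNS(=O)(=O)c2ccc(C)cc2)[C@H](OC(=O)c3ccccc3)[C@H]4COC(C)(C)O4 | intermediate
7 | 4-O-benzoyl-3-O-(2-diazopropanoyl)-1,2:5,6-di-O-isopropylidene-D-mannitol | C1OC(C)(C)O[C@H]1[C@@H](OC(=O)C(C)=[N+]=[N-])[C@H](OC(=O)c2ccccc2)[C@H]3COC(C)(C)O3 | intermediate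
8 | spiro γ-lactone (C8–C17 bond formed; C6 benzoate; two acetonides) | C1OC(C)(C)O[C@]12[C@@H](C)C(=O)O[C@H]2[C@H](OC(=O)c3ccccc3)[C@H]4COC(C)(C)O4 | intermediate
9 | C6 alcohol of the spiro lactone | C1OC(C)(C)O[C@]12[C@@H](C)C(=O)O[C@H]2[C@H](O)[C@H]3COC(C)(C)O3 | intermediate
10 | C4,C5,C6-triol (spiro acetonide kept) | C1OC(C)(C)O[C@]12[C@@H](C)C(=O)O[C@H]2[C@H](O)[C@H](O)CO | intermediate
11 | C4,C5,C6-tris(triethylsilyl) ether | C1OC(C)(C)O[C@]12[C@@H](C)C(=O)O[C@H]2[C@H](O[Si](CC)(CC)CC)[C@H](O[Si](CC)(CC)CC)CO[Si](CC)(CC)CC | intermediate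
12 | C4 aldehyde | C1OC(C)(C)O[C@]12[C@@H](C)C(=O)O[C@H]2[C@H](O[Si](CC)(CC)CC)[C@H](O[Si](CC)(CC)CC)C=O | intermediate
13 | (E)-alkenyl iodide (C3=C4) | C1OC(C)(C)O[C@]12[C@@H](C)C(=O)O[C@H]2[C@H](O[Si](CC)(CC)CC)[C@H](O[Si](CC)(CC)CC)/C=C/I | intermediate
14 | tetraol (C5, C6, C8, C9 hydroxyls) | OC[C@]1(O)[C@@H](C)C(=O)O[C@H]1[C@H](O)[C@H](O)/C=C/I | intermediate
15 | tetrakis(triethylsilyl) ether | CC[Si](CC)(CC)OC[C@]1(O[Si](CC)(CC)CC)[C@@H](C)C(=O)O[C@H]1[C@H](O[Si](CC)(CC)CC)[C@H](O[Si](CC)(CC)CC)/C=C/I | intermediate
16 | C9 aldehyde (chain fragment) | O=C[C@]1(O[Si](CC)(CC)CC)[C@@H](C)C(=O)O[C@H]1[C@H](O[Si](CC)(CC)CC)[C@H](O[Si](CC)(CC)CC)/C=C/I | intermediate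
17 | furan | c1ccoc1 | starting material
18 | methacrolein | CC(=C)C=O | starting material
19 | exo-2-formyl-endo-2-methyl-7-oxabicyclo[2.2.1]hept-5-ene | O=C[C@@]1(C)[C@@H]2C=C[C@@H](O2)C1 | intermediate
20 | exo-2-(hydroxymethyl)-endo-2-methyl-7-oxabicyclo[2.2.1]hept-5-ene | OC[C@@]1(C)[C@@H]2C=C[C@@H](O2)C1 | intermediate
21 | exo,exo-5,6-diol of 20 (triol) | OC[C@@]1(C)[C@@H]2[C@@H](O)[C@@H](O)[C@@H](O2)C1 | intermediate
22 | tris(tert-butyldimethylsilyl) ether of 21 | CC(C)(C)[Si](C)(C)OC[C@@]1(C)[C@@H]2[C@@H](O[Si](C)(C)C(C)(C)C)[C@@H](O[Si](C)(C)C(C)(C)C)[C@@H](O2)C1 | intermediate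
23 | bromo acetate (C14 acetate, C11 bromide) | CC(C)(C)[Si](C)(C)OC[C@@]1(C)[C@@H](OC(C)=O)[C@@H](O[Si](C)(C)C(C)(C)C)[C@@H](O[Si](C)(C)C(C)(C)C)[C@H](Br)C1 | intermediate
24 | cyclohexene (C10=C11) | CC(C)(C)[Si](C)(C)OC[C@@]1(C)[C@@H](OC(C)=O)[C@@H](O[Si](C)(C)C(C)(C)C)[C@@H](O[Si](C)(C)C(C)(C)C)C=C1 | intermediate
25 | primary alcohol (C2–OH) | OC[C@@]1(C)[C@@H](OC(C)=O)[C@@H](O[Si](C)(C)C(C)(C)C)[C@@H](O[Si](C)(C)C(C)(C)C)C=C1 | intermediate
26 | C2 triethylsilyl ether | CC[Si](CC)(CC)OC[C@@]1(C)[C@@H](OC(C)=O)[C@@H](O[Si](C)(C)C(C)(C)C)[C@@H](O[Si](C)(C)C(C)(C)C)C=C1 | intermediate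
27 | alkylborane (9-borabicyclononyl on C11) | CC[Si](CC)(CC)OC[C@@]1(C)[C@@H](OC(C)=O)[C@@H](O[Si](C)(C)C(C)(C)C)[C@@H](O[Si](C)(C)C(C)(C)C)[C@H](B2C3CCCC2CCC3)C1 | intermediate
28 | C11 alcohol | CC[Si](CC)(CC)OC[C@@]1(C)[C@@H](OC(C)=O)[C@@H](O[Si](C)(C)C(C)(C)C)[C@@H](O[Si](C)(C)C(C)(C)C)[C@H](O)C1 | intermediate
29 | ring A ketone | CC[Si](CC)(CC)OC[C@@]1(C)[C@@H](OC(C)=O)[C@@H](O[Si](C)(C)C(C)(C)C)[C@@H](O[Si](C)(C)C(C)(C)C)C(=O)C1 | intermediate
30 | lithium enolate of 29 (C10=C11) | CC[Si](CC)(CC)OC[C@@]1(C)[C@@H](OC(C)=O)[C@@H](O[Si](C)(C)C(C)(C)C)[C@@H](O[Si](C)(C)C(C)(C)C)C(O[Li])=C1 | intermediate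
31 | triisopropoxytitanium enolate of 29 | CC[Si](CC)(CC)OC[C@@]1(C)[C@@H](OC(C)=O)[C@@H](O[Si](C)(C)C(C)(C)C)[C@@H](O[Si](C)(C)C(C)(C)C)C(O[Ti](OC(C)C)(OC(C)C)OC(C)C)=C1 | intermediate
32 | aldol adduct (C9–OH) | CC[Si](CC)(CC)OC[C@@]1(C)[C@@H](OC(C)=O)[C@@H](O[Si](C)(C)C(C)(C)C)[C@@H](O[Si](C)(C)C(C)(C)C)C(=O)[C@@H]1[C@H](O)[C@]2(O[Si](CC)(CC)CC)[C@@H](C)C(=O)O[C@H]2[C@H](O[Si](CC)(CC)CC)[C@H](O[Si](CC)(CC)CC)/C=C/I | intermediate
33 | C9 triethylsilyl ether | CC[Si](CC)(CC)OC[C@@]1(C)[C@@H](OC(C)=O)[C@@H](O[Si](C)(C)C(C)(C)C)[C@@H](O[Si](C)(C)C(C)(C)C)C(=O)[C@@H]1[C@H](O[Si](CC)(CC)CC)[C@]2(O[Si](CC)(CC)CC)[C@@H](C)C(=O)O[C@H]2[C@H](O[Si](CC)(CC)CC)[C@H](O[Si](CC)(CC)CC)/C=C/I | intermediate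
34 | C2 aldehyde (seco compound) | O=C[C@@]1(C)[C@@H](OC(C)=O)[C@@H](O[Si](C)(C)C(C)(C)C)[C@@H](O[Si](C)(C)C(C)(C)C)C(=O)[C@@H]1[C@H](O[Si](CC)(CC)CC)[C@]2(O[Si](CC)(CC)CC)[C@@H](C)C(=O)O[C@H]2[C@H](O[Si](CC)(CC)CC)[C@H](O[Si](CC)(CC)CC)/C=C/I | intermediate
35 | ring B allylic alcohol (C2–OH, E-C3=C4) | O[C@@H]4[C@@]1(C)[C@@H](OC(C)=O)[C@@H](O[Si](C)(C)C(C)(C)C)[C@@H](O[Si](C)(C)C(C)(C)C)C(=O)[C@@H]1[C@H](O[Si](CC)(CC)CC)[C@]2(O[Si](CC)(CC)CC)[C@@H](C)C(=O)O[C@H]2[C@H](O[Si](CC)(CC)CC)[C@H](O[Si](CC)(CC)CC)/C=C/4 | intermediate
36 | C2 isobutyrate | CC(C)C(=O)O[C@@H]4[C@@]1(C)[C@@H](OC(C)=O)[C@@H](O[Si](C)(C)C(C)(C)C)[C@@H](O[Si](C)(C)C(C)(C)C)C(=O)[C@@H]1[C@H](O[Si](CC)(CC)CC)[C@]2(O[Si](CC)(CC)CC)[C@@H](C)C(=O)O[C@H]2[C@H](O[Si](CC)(CC)CC)[C@H](O[Si](CC)(CC)CC)/C=C/4 | intermediate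
37 | C5,C6-diol | CC(C)C(=O)O[C@@H]4[C@@]1(C)[C@@H](OC(C)=O)[C@@H](O[Si](C)(C)C(C)(C)C)[C@@H](O[Si](C)(C)C(C)(C)C)C(=O)[C@@H]1[C@H](O[Si](CC)(CC)CC)[C@]2(O[Si](CC)(CC)CC)[C@@H](C)C(=O)O[C@H]2[C@H](O)[C@H](O)/C=C/4 | intermediate
38 | C5 enone (C6–OH) | CC(C)C(=O)O[C@@H]4[C@@]1(C)[C@@H](OC(C)=O)[C@@H](O[Si](C)(C)C(C)(C)C)[C@@H](O[Si](C)(C)C(C)(C)C)C(=O)[C@@H]1[C@H](O[Si](CC)(CC)CC)[C@]2(O[Si](CC)(CC)CC)[C@@H](C)C(=O)O[C@H]2[C@H](O)C(=O)/C=C/4 | intermediate
39 | C6 triethylsilyl ether of the enone | CC(C)C(=O)O[C@@H]4[C@@]1(C)[C@@H](OC(C)=O)[C@@H](O[Si](C)(C)C(C)(C)C)[C@@H](O[Si](C)(C)C(C)(C)C)C(=O)[C@@H]1[C@H](O[Si](CC)(CC)CC)[C@]2(O[Si](CC)(CC)CC)[C@@H](C)C(=O)O[C@H]2[C@H](O[Si](CC)(CC)CC)C(=O)/C=C/4 | intermediate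
40 | diketone (C5, C11) | CC(C)C(=O)O[C@@H]4[C@@]1(C)[C@@H](OC(C)=O)[C@@H](O[Si](C)(C)C(C)(C)C)[C@@H](O[Si](C)(C)C(C)(C)C)C(=O)[C@@H]1[C@H](O[Si](CC)(CC)CC)[C@]2(O[Si](CC)(CC)CC)[C@@H](C)C(=O)O[C@H]2[C@H](O[Si](CC)(CC)CC)C(=O)CC4 | intermediate
41 | bis(methylene) compound | CC(C)C(=O)O[C@@H]4[C@@]1(C)[C@@H](OC(C)=O)[C@@H](O[Si](C)(C)C(C)(C)C)[C@@H](O[Si](C)(C)C(C)(C)C)C(=C)[C@@H]1[C@H](O[Si](CC)(CC)CC)[C@]2(O[Si](CC)(CC)CC)[C@@H](C)C(=O)O[C@H]2[C@H](O[Si](CC)(CC)CC)C(=C)CC4 | intermediate
42 | triol (C6, C8, C9 hydroxyls) | CC(C)C(=O)O[C@@H]4[C@@]1(C)[C@@H](OC(C)=O)[C@@H](O[Si](C)(C)C(C)(C)C)[C@@H](O[Si](C)(C)C(C)(C)C)C(=C)[C@@H]1[C@H](O)[C@]2(O)[C@@H](C)C(=O)O[C@H]2[C@H](O)C(=C)CC4 | intermediate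
43 | C6 chloride | CC(C)C(=O)O[C@@H]4[C@@]1(C)[C@@H](OC(C)=O)[C@@H](O[Si](C)(C)C(C)(C)C)[C@@H](O[Si](C)(C)C(C)(C)C)C(=C)[C@@H]1[C@H](O)[C@]2(O)[C@@H](C)C(=O)O[C@H]2[C@@H](Cl)C(=C)CC4 | intermediate
44 | tetraol (C8, C9, C12, C13 hydroxyls) | CC(C)C(=O)O[C@@H]4[C@@]1(C)[C@@H](OC(C)=O)[C@@H](O)[C@@H](O)C(=C)[C@@H]1[C@H](O)[C@]2(O)[C@@H](C)C(=O)O[C@H]2[C@@H](Cl)C(=C)CC4 | intermediate
45 | C13 isovalerate | CC(C)C(=O)O[C@@H]4[C@@]1(C)[C@@H](OC(C)=O)[C@@H](OC(=O)CC(C)C)[C@@H](O)C(=C)[C@@H]1[C@H](O)[C@]2(O)[C@@H](C)C(=O)O[C@H]2[C@@H](Cl)C(=C)CC4 | intermediate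
46 | spiro-epoxide | CC(C)C(=O)O[C@@H]4[C@@]1(C)[C@@H](OC(C)=O)[C@@H](OC(=O)CC(C)C)[C@@H](O)[C@]3(CO3)[C@@H]1[C@H](O)[C@]2(O)[C@@H](C)C(=O)O[C@H]2[C@@H](Cl)C(=C)CC4 | intermediate
47 | CNP0231073.1 | C=C1CC[C@H](OC(=O)C(C)C)[C@@]2(C)[C@@H](OC(C)=O)[C@@H](OC(=O)CC(C)C)[C@@H](OC(C)=O)[C@]3(CO3)[C@@H]2[C@H](OC(C)=O)[C@]2(O)[C@@H](C)C(=O)O[C@H]2[C@H]1Cl | target

## Step count and least certain steps

Total: 38 steps. Longest linear sequence: 28 steps (1 to 47 through steps 1, 3 to 13 and 23 to 38). Step 2 makes the reagent 5, and steps 14 to 22 make the ring A fragment 29.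

**Step 5 (key step).** The most likely failure is diversion of the carbenoid before insertion: a 1,2-hydride shift from the C18 methyl group to the acrylate, or attack on the dioxolane oxygen with ylide rearrangement. Both are known side paths of α-alkyl carbenoids beside ether oxygens. The fallback sets out from 2 and avoids the α-methyl carbenoid. Acylation with bromoacetyl bromide should give the bromoacetate F1. N,N′-Ditosylhydrazine and DBU should convert it into the diazoacetate F2. Rh2(OAc)4 should then effect the better-precedented insertion of a diazoacetate into the C8–H bond, giving the lactone without the C18 methyl group F3. Methylation of its lithium enolate (LiN(SiMe3)2, MeI, −78 °C), with equilibration in step 6, comes back to the route at 8.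

**Step 14.** The risk is low conversion and low enantiofacial control, since methacrolein is less reactive toward furan than the 2-haloacroleins for which this catalysis is established. The fallback sets out from 17 and 18. A BF3·OEt2-promoted cycloaddition with NaBH4 work-up should give the racemic alcohol F4. Lipase-catalysed acetylation with vinyl acetate should convert the unwanted enantiomer into its acetate F5 and leave the wanted one. This comes back at 20.

**Step 23.** The risk is poor facial selectivity at C10 and poor syn/anti selectivity between two hindered partners, plus retro-aldol loss on warming. The ring A conformer that reacts is not secured, and closed transition states of cyclic enolates tend to the anti adduct. The fallback changes to an open transition state. From 29, LiN(SiMe3)2 and Me3SiCl should give the trimethylsilyl enol ether F6. A Mukaiyama aldol addition of F6 to 16 with BF3·OEt2 at −78 °C comes back at 32.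

**Step 26.** The risks are oligomerisation in competition with ring closure at a neopentyl aldehyde, and formation of the wrong C2 epimer, because the facial course rests only on the ring-forming conformation. The fallback for the epimer problem sets out from 35 as an epimer mixture. Dess–Martin oxidation should give the C2 enone F7. A Corey–Bakshi–Shibata reduction with the appropriate catalyst enantiomer sets C2 under reagent control and comes back at 35.

**Step 34.** The risks are allylic transposition (SN2′ to the primary C16 chloride) and incomplete inversion through ion-pair collapse. Backside approach to C6 is partly shielded within the ten-membered ring. The fallback separates activation from displacement. From 42, MsCl and Et3N at −40 °C should give the C6 mesylate F8. Displacement with Bu4NCl in acetone at low temperature comes back at 43.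

## Further compounds

F1 | step 5 | 4-O-benzoyl-3-O-(bromoacetyl)-1,2:5,6-di-O-isopropylidene-D-mannitol | C1OC(C)(C)O[C@H]1[C@@H](OC(=O)CBr)[C@H](OC(=O)c2ccccc2)[C@H]3COC(C)(C)O3
F2 | step 5 | 4-O-benzoyl-3-O-(diazoacetyl)-1,2:5,6-di-O-isopropylidene-D-mannitol | C1OC(C)(C)O[C@H]1[C@@H](OC(=O)C=[N+]=[N-])[C@H](OC(=O)c2ccccc2)[C@H]3COC(C)(C)O3
F3 | step 5 | spiro γ-lactone without the C18 methyl group | C1OC(C)(C)O[C@]12CC(=O)O[C@H]2[C@H](OC(=O)c3ccccc3)[C@H]4COC(C)(C)O4
F4 | step 14 | racemic exo-2-(hydroxymethyl)-endo-2-methyl-7-oxabicyclo[2.2.1]hept-5-ene | OC[C@@]1(C)[C@@H]2C=C[C@@H](O2)C1.OC[C@]1(C)[C@H]2C=C[C@H](O2)C1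
F5 | step 14 | acetate of the enantiomer of 20 | CC(=O)OC[C@]1(C)[C@H]2C=C[C@H](O2)C1
F6 | step 23 | trimethylsilyl enol ether of 29 (C10=C11) | CC[Si](CC)(CC)OC[C@@]1(C)[C@@H](OC(C)=O)[C@@H](O[Si](C)(C)C(C)(C)C)[C@@H](O[Si](C)(C)C(C)(C)C)C(O[Si](C)(C)C)=C1
F7 | step 26 | C2 enone (C2=O conjugated to E-C3=C4) | O=C4[C@@]1(C)[C@@H](OC(C)=O)[C@@H](O[Si](C)(C)C(C)(C)C)[C@@H](O[Si](C)(C)C(C)(C)C)C(=O)[C@@H]1[C@H](O[Si](CC)(CC)CC)[C@]2(O[Si](CC)(CC)CC)[C@@H](C)C(=O)O[C@H]2[C@H](O[Si](CC)(CC)CC)[C@H](O[Si](CC)(CC)CC)/C=C/4
F8 | step 34 | C6 mesylate of 42 | CC(C)C(=O)O[C@@H]4[C@@]1(C)[C@@H](OC(C)=O)[C@@H](O[Si](C)(C)C(C)(C)C)[C@@H](O[Si](C)(C)C(C)(C)C)C(=C)[C@@H]1[C@H](O)[C@]2(O)[C@@H](C)C(=O)O[C@H]2[C@H](OS(C)(=O)=O)C(=C)CC4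
A1 | alternative 1 | ring B chlorohydrin with C19 methyl ester and C8 trimethylsilyl ether | C=C1CC[C@H](OC(=O)C(C)C)[C@@]2(C)[C@@H](OC(C)=O)[C@@H](OC(=O)CC(C)C)[C@@H](OC(C)=O)[C@]3(CO3)[C@@H]2[C@H](OC(C)=O)[C@](O[Si](C)(C)C)([C@@H](C)C(=O)OC)[C@@H](O)[C@H]1Cl
A2 | alternative 2 | ring A cyclohexene aldehyde with C1, C10, C11 and C14 set | O=C[C@@]1(C)[C@@H](OC(C)=O)C=C[C@@H](OC(C)=O)[C@@H]1[C@H]2COC(C)(C)O2
A3 | alternative 3 | bicyclic core with C14 hydroxyl and C11=C20 methylene | O=C1CC[C@H](OC(=O)C(C)C)[C@@]2(C)[C@@H](O)[C@@H](OC(=O)CC(C)C)[C@@H](OC(C)=O)C(=C)[C@@H]2[C@H](OC(C)=O)[C@]3(O)[C@@H](C)C(=O)O[C@H]3[C@@H]1O[Si](C)(C)C(C)(C)C
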